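**Retrosynthetic overview** (ring A = para-phenylene, ring B = methoxy ring, ring C = meta-phenylene, ring D = phenol ring)

1. Target 27 comes from benzyl ether 26 by hydrogenolysis. Ring C carries only the ring B oxygen at C1 and the CH2CH2 bridge at C3, with C2, C4, C5 and C6 as CH. It is therefore cut into an acetylene equivalent (C4–C5) and the 2-aryloxy-4-alkylbuta-1,3-diene C6=C1–C2=C3 held in macrocycle 22 (Diels–Alder, then loss of two sulfinic acids).
2. Diene 22 comes from seco ethynyl ether 19: ring-closing enyne metathesis forms C2=C3 and C1=C6 of the future ring C and closes the 18-membered ring.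
3. 19 comes from phenol 13 (trichloroethylene, then n-BuLi); 13 comes from an Ullmann ether coupling of ring D phenol 5 with ring A–B bromide 11.
4. 5 comes from 3,4-dihydroxybenzaldehyde (benzylation, allylation, deoxygenation); 11 comes from o-vanillin and a 4-bromobenzyl phosphonium salt (Wittig, diimide).
5. Ring order: rings D, A and B are bought in; the macrocycle is closed in step 11; ring C is built last (steps 12 and 13).

Key step: step 11

Remark: stilbene 10 is carried as an E/Z mixture and adduct 24 as a mixture of diastereomers, because steps 6 and 13 erase these stereo-elements; the target has no stereocentre.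

**Route**

Step 1
Reactants: 1 3,4-dihydroxybenzaldehyde
Product: 2 4-(benzyloxy)-3-hydroxybenzaldehyde
Conditions: BnBr (1.05 equiv), NaHCO3, NaI (cat.), DMF, 40 °C
Reagents that add atoms: benzyl bromide, BrCc1ccccc1
Why: Williamson etherification; the 4-OH, para to the formyl group, is the more acidic phenol and the one ionised by NaHCO3, so benzylation should occur there selectively.

Step 2
Reactants: 2 4-(benzyloxy)-3-hydroxybenzaldehyde; 3 allylmagnesium bromide
Product: 4 1-[4-(benzyloxy)-3-hydroxyphenyl]but-3-en-1-ol (racemic)
Conditions: allylMgBr (2.3 equiv), THF, −78 to 0 °C; sat. aq NH4Cl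
Reagents that add atoms: none
Why: Grignard 1,2-addition to the aldehyde after the first equivalent has deprotonated the phenol; the carbinol centre forms racemic and is removed in step 3.

Step 3
Reactants: 4 1-[4-(benzyloxy)-3-hydroxyphenyl]but-3-en-1-ol
Product: 5 2-(benzyloxy)-5-(but-3-en-1-yl)phenol
Conditions: Et3SiH (3 equiv), TFA, CH2Cl2, −10 to 0 °C
Reagents that add atoms: none
Why: Ionic hydrogenation; the benzylic cation stabilised by the para benzyloxy group should be trapped by the silane hydride faster than it loses a proton, and the monosubstituted alkene is not protonated under these conditions.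

Step 4
Reactants: 6 o-vanillin (2-hydroxy-3-methoxybenzaldehyde)
Product: 7 3-methoxy-2-(methoxymethoxy)benzaldehyde
Conditions: MOMCl, i-Pr2NEt, CH2Cl2, 0 °C to rt
Reagents that add atoms: chloromethyl methyl ether, COCCl
Why: Methoxymethyl protection of the phenol; the acetal tolerates the ylide, diimide and hot carbonate of steps 5–7 and is later removed by mild acid that spares the benzyl ether and the alkene.

Step 5
Reactants: 7 3-methoxy-2-(methoxymethoxy)benzaldehyde; 8 (4-bromobenzyl)triphenylphosphonium bromide
Product: 10 1-bromo-4-{2-[3-methoxy-2-(methoxymethoxy)phenyl]ethenyl}benzene (E/Z mixture), via (4-bromobenzylidene)triphenylphosphorane 9 (not isolated)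
Conditions: KOtBu, THF, 0 °C; then 7, 0 °C to rt
Reagents that add atoms: none
Why: Wittig olefination with a semi-stabilised benzylide; the alkene geometry is irrelevant because the double bond is saturated in step 6.

Step 6
Reactants: 10 1-bromo-4-{2-[3-methoxy-2-(methoxymethoxy)phenyl]ethenyl}benzene
Product: 11 1-bromo-4-{2-[3-methoxy-2-(methoxymethoxy)phenyl]ethyl}benzene
Conditions: TsNHNH2, NaOAc, DME/H2O, reflux
Reagents that add atoms: none
Why: Diimide reduction; diimide generated from the sulfonyl hydrazide transfers two hydrogens to the C=C only, so the aryl bromide, which Pd/H2 would remove, and the acetal are retained.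

Step 7
Reactants: 5 2-(benzyloxy)-5-(but-3-en-1-yl)phenol; 11 1-bromo-4-{2-[3-methoxy-2-(methoxymethoxy)phenyl]ethyl}benzene
Product: 12 1-(benzyloxy)-4-(but-3-en-1-yl)-2-(4-{2-[3-methoxy-2-(methoxymethoxy)phenyl]ethyl}phenoxy)benzene
Conditions: CuI (10 mol%), N,N-dimethylglycine·HCl (30 mol%), Cs2CO3, 1,4-dioxane, 100 °C
Reagents that add atoms: none
Why: Ligand-accelerated Ullmann diaryl ether synthesis between an unhindered para-alkyl aryl bromide and an electron-rich ortho-alkoxy phenoxide; the alkene, acetal and benzyl ether are inert to copper and carbonate.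

Step 8
Reactants: 12 1-(benzyloxy)-4-(but-3-en-1-yl)-2-(4-{2-[3-methoxy-2-(methoxymethoxy)phenyl]ethyl}phenoxy)benzene
Product: 13 2-(2-{4-[2-(benzyloxy)-5-(but-3-en-1-yl)phenoxy]phenyl}ethyl)-6-methoxyphenol
Conditions: TsOH·H2O (0.2 equiv), MeOH/THF, 50 °C
Reagents that add atoms: none
Why: Acid-catalysed transacetalisation of the aryl methoxymethyl ether to methanol; the benzyl ether, diaryl ether and terminal alkene are stable to this acid.

Step 9
Reactants: 13 2-(2-{4-[2-(benzyloxy)-5-(but-3-en-1-yl)phenoxy]phenyl}ethyl)-6-methoxyphenol; 14 trichloroethylene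
Product: 16 (E)-1,2-dichlorovinyl ether of phenol 13, via dichloroacetylene 15 (not isolated)
Conditions: K2CO3, DMF, 70 °C
Reagents that add atoms: none
Why: Base eliminates HCl from trichloroethylene, and the phenoxide adds anti to the resulting dichloroacetylene to give the (E)-dichlorovinyl ether; the small sp electrophile reaches the oxygen flanked by OMe and the CH2CH2 chain without difficulty.

Step 10
Reactants: 16 (E)-1,2-dichlorovinyl ether of phenol 13
Product: 19 ethynyl ether of phenol 13 (seco precursor), via chloroethynyl ether 17 (not isolated), via lithium acetylide 18 (not isolated)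
Conditions: n-BuLi (2.5 equiv), THF, −78 to −40 °C; then H2O, −78 °C
Reagents that add atoms: none
Why: Alkynyl ether synthesis from a dichlorovinyl ether: elimination of HCl gives the chloroalkyne, chlorine–lithium exchange gives the acetylide, and cold protonation gives the terminal ynol ether, which is used at once.

Step 11
Reactants: 19 ethynyl ether of phenol 13 (seco precursor); 20 ethylene
Product: 22 macrocyclic (E)-2-aryloxy-1,3-diene (18-membered ring), via acyclic 2-aryloxybuta-1,3-diene 21 (not isolated)
Conditions: RuCl2(=CHPh)(PCy3)(H2IMes) (second-generation Grubbs catalyst, 10 mol%), ethylene (1 atm), CH2Cl2 (1 mM), 40 °C; then argon sparge, 40 °C; basic alumina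
Reagents that add atoms: none
Why: The ruthenium methylidene formed under ethylene adds to the polarised, electron-rich C≡C of the ethynyl ether through a ruthenacyclobutene, and ethylene releases the vinylcarbene as 2-aryloxybutadiene 21 (either sense of addition leads to the same diene). The closest known reactions are ethylene-mediated enyne metathesis of alkynyl ethers and macrocyclic ring-closing enyne metathesis run under ethylene. The monosubstituted vinyl end of 21 then undergoes ring-closing metathesis with the butenyl alkene of ring D, closing the 18-membered ring in the endo mode: both former alkyne carbons lie in the ring, the methylene is exocyclic, and the new bonds are the future C2=C3 and C1=C6 of ring C. No stereocentre is formed; the E geometry of the ring alkene is expected from thermodynamic control in an unstrained 18-membered ring. The step needs endo over exo closure and cyclisation over oligomerisation: the first should follow from the much lower metathesis reactivity of the 1,1-disubstituted aryloxy alkene compared with the vinyl group and from the large ring size, the second from millimolar dilution and removal of ethylene with argon once 21 has formed.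

Step 12
Reactants: 22 macrocyclic (E)-2-aryloxy-1,3-diene; 23 (E)-1,2-bis(phenylsulfonyl)ethylene
Product: 24 Diels–Alder adduct, a 4,5-bis(phenylsulfonyl)cyclohexene fused 1,3 into the macrocycle (racemic, trans-disulfonyl, mixture of epimers at the alkyl-bearing carbon)
Conditions: 23 (1.5 equiv), toluene, 90 °C
Reagents that add atoms: none
Why: Normal-electron-demand Diels–Alder reaction of the electron-rich diene, whose s-cis form has the same 1,3 geometry as the final meta-phenylene, with a doubly activated symmetric dienophile; the sulfonyl groups are trans from the E-dienophile and all three new stereocentres are erased in step 13.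

Step 13
Reactants: 24 Diels–Alder adduct
Product: 26 O-benzyl ether of the target, via vinyl sulfone cyclohexa-1,4-diene 25 (not isolated)
Conditions: KOtBu (4 equiv), THF, 0 °C to rt
Reagents that add atoms: none
Why: E1cB loss of the first sulfinate gives vinyl sulfone 25; base-mediated isomerisation to the allylic sulfone and a second elimination, driven by aromatisation, should give ring C without an oxidant.

Step 14
Reactants: 26 O-benzyl ether of the target
Product: 27 target
Conditions: H2 (1 atm), 10% Pd/C, EtOAc/EtOH, rt
Reagents that add atoms: none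
Why: Hydrogenolysis of the aryl benzyl ether; no other reducible group remains and the aryl methyl and diaryl ethers are stable.

**Compound list**

1 | 3,4-dihydroxybenzaldehyde | O=Cc1ccc(O)c(O)c1 | starting material
2 | 4-(benzyloxy)-3-hydroxybenzaldehyde | O=Cc1ccc(OCc2ccccc2)c(O)c1 | intermediate
3 | allylmagnesium bromide | C=CC[Mg]Br | starting material
4 | 1-[4-(benzyloxy)-3-hydroxyphenyl]but-3-en-1-ol (racemic) | C=CCC(O)c1ccc(OCc2ccccc2)c(O)c1 | intermediate
5 | 2-(benzyloxy)-5-(but-3-en-1-yl)phenol | C=CCCc1ccc(OCc2ccccc2)c(O)c1 | intermediate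
6 | o-vanillin (2-hydroxy-3-methoxybenzaldehyde) | COc1cccc(C=O)c1O | starting material
7 | 3-methoxy-2-(methoxymethoxy)benzaldehyde | COCOc1c(OC)cccc1C=O | intermediate
8 | (4-bromobenzyl)triphenylphosphonium bromide | [Br-].Brc1ccc(C[P+](c2ccccc2)(c2ccccc2)c2ccccc2)cc1 | starting material
9 | (4-bromobenzylidene)triphenylphosphorane | Brc1ccc(C=P(c2ccccc2)(c2ccccc2)c2ccccc2)cc1 | intermediate
10 | 1-bromo-4-{2-[3-methoxy-2-(methoxymethoxy)phenyl]ethenyl}benzene (E/Z mixture) | COCOc1c(OC)cccc1C=Cc1ccc(Br)cc1 | intermediate
11 | 1-bromo-4-{2-[3-methoxy-2-(methoxymethoxy)phenyl]ethyl}benzene | COCOc1c(OC)cccc1CCc1ccc(Br)cc1 | intermediate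
12 | 1-(benzyloxy)-4-(but-3-en-1-yl)-2-(4-{2-[3-methoxy-2-(methoxymethoxy)phenyl]ethyl}phenoxy)benzene | COCOc1c(OC)cccc1CCc1ccc(Oc2cc(CCC=C)ccc2OCc2ccccc2)cc1 | intermediate
13 | 2-(2-{4-[2-(benzyloxy)-5-(but-3-en-1-yl)phenoxy]phenyl}ethyl)-6-methoxyphenol | COc1cccc(CCc2ccc(Oc3cc(CCC=C)ccc3OCc3ccccc3)cc2)c1O | intermediate
14 | trichloroethylene | ClC=C(Cl)Cl | starting material
15 | dichloroacetylene | ClC#CCl | intermediate
16 | (E)-1,2-dichlorovinyl ether of phenol 13 (chlorines trans) | COc1cccc(CCc2ccc(Oc3cc(CCC=C)ccc3OCc3ccccc3)cc2)c1O/C(Cl)=C\Cl | intermediate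
17 | chloroethynyl ether of phenol 13 | COc1cccc(CCc2ccc(Oc3cc(CCC=C)ccc3OCc3ccccc3)cc2)c1OC#CCl | intermediate
18 | lithium acetylide of ethynyl ether 19 | COc1cccc(CCc2ccc(Oc3cc(CCC=C)ccc3OCc3ccccc3)cc2)c1OC#C[Li] | intermediate
19 | 1-(benzyloxy)-4-(but-3-en-1-yl)-2-(4-{2-[2-(ethynyloxy)-3-methoxyphenyl]ethyl}phenoxy)benzene (seco precursor) | COc1cccc(CCc2ccc(Oc3cc(CCC=C)ccc3OCc4ccccc4)cc2)c1OC#C | intermediate
20 | ethylene | C=C | starting material
21 | buta-1,3-dien-2-yl ether of phenol 13 (acyclic triene) | COc1cccc(CCc2ccc(Oc3cc(CCC=C)ccc3OCc3ccccc3)cc2)c1OC(=C)C=C | intermediate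
22 | 18-membered macrocycle in which the ring B oxygen carries C(=CH2)–CH=CH (E), joined through CH2CH2 to ring D | COc1cccc2c1OC(=C)/C=C/CCc1ccc(OCc3ccccc3)c(c1)Oc1ccc(cc1)CC2 | intermediate
23 | (E)-1,2-bis(phenylsulfonyl)ethylene | O=S(=O)(/C=C/S(=O)(=O)c1ccccc1)c1ccccc1 | starting material
24 | Diels–Alder adduct: 1-aryloxy-3-alkyl-4,5-bis(phenylsulfonyl)cyclohexene in the macrocycle (racemic, sulfonyl groups trans, alkyl-bearing carbon unassigned) | COc1cccc2c1OC3=CC([C@@H]([C@H](C3)S(=O)(=O)c3ccccc3)S(=O)(=O)c3ccccc3)CCc3ccc(OCc4ccccc4)c(c3)Oc3ccc(cc3)CC2 | intermediate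
25 | vinyl sulfone cyclohexa-1,4-diene after loss of one sulfinate (racemic, one regioisomer drawn) | COc1cccc2c1OC3=CC(C=C(C3)S(=O)(=O)c3ccccc3)CCc3ccc(OCc4ccccc4)c(c3)Oc3ccc(cc3)CC2 | intermediate
26 | O-benzyl ether of the target (ring C aromatic, ring D OBn) | COc1cccc2c1Oc1cccc(c1)CCc1ccc(OCc3ccccc3)c(c1)Oc1ccc(cc1)CC2 | intermediate
27 | target CNP0309263.0 | COc1cccc2c1Oc1cccc(c1)CCc1ccc(O)c(c1)Oc1ccc(cc1)CC2 | target

**Step count and risks**

Total step count: 14. Longest linear sequence: 11 steps (steps 4–14 from o-vanillin, or steps 1–3 and 7–14 from 3,4-dihydroxybenzaldehyde).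

Steps most likely to fail:

Step 11. The ruthenium may be held as an unreactive aryloxy-substituted carbene after the alkyne step. The butenyl ends may also oligomerise by intermolecular metathesis, or the ring may close through the 1,1-disubstituted enol ether alkene (exo mode). The fallback sets out from phenol 13 and comes back to the route at diene 22, closing the same C2=C3 bond by olefination instead of metathesis. Phenol 13 is esterified with diethylphosphonoacetic acid (EDC·HCl, DMAP, CH2Cl2) to the aryl diethylphosphonoacetate F1. The butenyl alkene of F1 is cleaved (OsO4 cat., NaIO4, 2,6-lutidine, dioxane/H2O) to the 3-arylpropanal F2. Intramolecular Horner–Wadsworth–Emmons olefination at high dilution (LiCl, i-Pr2NEt, MeCN) should give the 18-membered macrocyclic (E)-enoate F3. Methylenation of its aryl ester carbonyl with Cp2Ti(μ-Cl)(μ-CH2)AlMe2 (Tebbe reagent; pyridine, THF, −40 to 0 °C) installs the exocyclic methylene and gives 22.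

Step 10. The terminal aryl ethynyl ether may be lost by hydration or oligomerisation during warming and isolation, and excess n-BuLi may lithiate a ring. The fallback sets out from phenol 13 and comes back at triene 21, avoiding any ynol ether. Phenol 13 is acylated (acryloyl chloride, Et3N, CH2Cl2, 0 °C) to the aryl acrylate F4. Its ester carbonyl is methylenated with Cp2Ti(μ-Cl)(μ-CH2)AlMe2 to give 21 as an isolated compound. 21 is then closed to 22 by ring-closing metathesis with the catalyst of step 11 under argon, without ethylene.

Step 13. The elimination may stop after the first sulfinate has left, and the enol ether may be degraded on prolonged exposure to strong base. The fallback sets out from diene 22 and comes back at benzyl ether 26, replacing base-induced double elimination by thermal elimination and dehydrogenation. Diene 22 is heated with phenyl vinyl sulfoxide (toluene, 110 °C, solid NaHCO3) to give the sulfoxide adduct F5 (isomer mixture). F5 loses benzenesulfenic acid by syn-elimination in the same flask to give the macrocyclic cyclohexadiene F6. F6 is dehydrogenated with DDQ (benzene, rt) to 26.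

**Further compounds**

F1 | step 11 | aryl diethylphosphonoacetate of phenol 13 | COc1cccc(CCc2ccc(Oc3cc(CCC=C)ccc3OCc3ccccc3)cc2)c1OC(=O)CP(=O)(OCC)OCC
F2 | step 11 | 3-arylpropanal from cleavage of the butenyl alkene of F1 | COc1cccc(CCc2ccc(Oc3cc(CCC=O)ccc3OCc3ccccc3)cc2)c1OC(=O)CP(=O)(OCC)OCC
F3 | step 11 | 18-membered macrocyclic (E)-enoate (aryl ester of ring B) | COc1cccc2c1OC(=O)/C=C/CCc1ccc(OCc3ccccc3)c(c1)Oc1ccc(cc1)CC2
F4 | step 10 | aryl acrylate of phenol 13 | COc1cccc(CCc2ccc(Oc3cc(CCC=C)ccc3OCc3ccccc3)cc2)c1OC(=O)C=C
F5 | step 13 | Diels–Alder adduct of 22 with phenyl vinyl sulfoxide (isomer mixture) | COc1cccc2c1OC3=CC(C(CC3)S(=O)c3ccccc3)CCc3ccc(OCc4ccccc4)c(c3)Oc3ccc(cc3)CC2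
F6 | step 13 | macrocyclic 1-aryloxy-3-alkylcyclohexa-1,4-diene | COc1cccc2c1OC3=CC(C=CC3)CCc3ccc(OCc4ccccc4)c(c3)Oc3ccc(cc3)CC2
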